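**Retrosynthetic overview**

1. Target ⇐ butenolide 24 (opened last) ⇐ aldehyde 20 + methyl propiolate; C12 comes from a catalytic asymmetric alkynylation and the 13Z geometry from a syn-carbocupration.
2. 20 ⇐ trans-decalin allylsilane 17 (protodesilylation gives C8=C17 and 9α-H) ⇐ Δ4-enoate 15 (reductive methylation gives 5α-H, 4α-CH3, 4β-CO2R) ⇐ dienone 12.
3. 12 ⇐ achiral open-chain dienynone 11 by an intramolecular Diels–Alder reaction that closes rings A and B at once (bonds C6–C7 and C5–C10) and creates only the quaternary C10.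
4. Enabling feature: ring B (C5–C10) is a methylenecyclohexane whose exocyclic C8=C17 is flanked by C7 and C9. This is the retron of the [4+2] adduct of a 2-(silylmethyl)buta-1,3-diene C7=C8–C9=C10 after allyl transposition; C5–C6 is the dienophile (as an alkyne), the C1–C4 chain of ring A is the tether, and C4 carries the activating carbonyl that later becomes C4(CH3)CO2H.
5. 11 ⇐ 2-acetyl-γ-butyrolactone (C8–C12, C20) + enynol 4 (C1–C6) + Me3SiCH2MgCl (C7, C17). Ring order: A and B together (step 8), then the butenolide transiently (step 16, opened in step 17).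

Key step: step 8

Remark: labdane numbering (C1–C20) is used throughout; the free γ-hydroxy-(Z)-enoic acid of the target is assumed to be isolable without relactonisation if the final acidification is stopped at pH 4–5 in the cold.

**Route**

Step 1
Reactants: 1 2-acetyl-γ-butyrolactone
Product: 2 (E)-1-(2-oxodihydrofuran-3(2H)-ylidene)ethyl trifluoromethanesulfonate
Conditions: Tf2O, aq. Me4NOH, toluene, 5 °C
Reagents that add atoms: trifluoromethanesulfonic anhydride O=S(=O)(OS(=O)(=O)C(F)(F)F)C(F)(F)F
Why: O-triflation of the non-chelated tetramethylammonium enolate of the β-keto lactone should occur on the ketone oxygen of the anti (W-shaped) enolate, placing OTf trans to the lactone carbonyl (E, stereoselective enol triflate formation of a β-keto ester).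

Step 2
Reactants: 3 3-(trimethylsilyl)propynal
Product: 4 rac-1-(trimethylsilyl)hex-5-en-1-yn-3-ol
Conditions: allylMgBr, THF, −78 °C; aq. NH4Cl
Reagents that add atoms: allylmagnesium bromide C=CC[Mg]Br
Why: Grignard 1,2-addition to the ynal gives the C1–C6 fragment, and no stereocontrol is needed because the carbinol carbon becomes the C4 ketone in step 7.

Step 3
Reactants: 4 rac-1-(trimethylsilyl)hex-5-en-1-yn-3-ol; 2 enol triflate
Product: 6 (E)-3-[6-hydroxy-8-(trimethylsilyl)oct-7-yn-2-ylidene]dihydrofuran-2(3H)-one, via borane 5 (not isolated)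
Conditions: 9-BBN (2.3 equiv), THF, 0 °C → rt; then 2, Pd(dppf)Cl2 (5 mol%), AsPh3, aq. K3PO4, DMF, rt
Reagents that add atoms: none
Why: 9-BBN should hydroborate the terminal alkene anti-Markovnikov in preference to the silyl-capped alkyne (the hydroxyl only consumes one equivalent as the borinate), and the B-alkyl Suzuki–Miyaura coupling proceeds with retention of the triflate geometry, fixing the tetrasubstituted C9=C10 bond with C1 cis to C11.

Step 4
Reactants: 6 alkylidene lactone
Product: 8 (E)-3-(2-hydroxyethyl)-4-methyl-10-(trimethylsilyl)-2-[(trimethylsilyl)methyl]deca-1,3-dien-9-yn-8-ol, via carbinol 7 (not isolated)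
Conditions: Me3SiCH2MgCl (6 equiv), CeCl3 (6 equiv), THF, −78 °C → rt; aq. NH4Cl; then SiO2, CH2Cl2, rt
Reagents that add atoms: (trimethylsilyl)methylmagnesium chloride C[Si](C)(C)C[Mg]Cl
Why: cerium-mediated double addition of the silylmethyl Grignard reagent to the lactone carbonyl gives the ring-opened bis(β-silyl) carbinol, and Peterson elimination of one β-silyl group should unveil the 2-(silylmethyl)-1,3-diene C7=C8(CH2Si)–C9=C10 together with the free C12 hydroxyl.

Step 5
Reactants: 8 diene diol
Product: 9 (E)-4-methyl-3-[2-(triisopropylsilyloxy)ethyl]-10-(trimethylsilyl)-2-[(trimethylsilyl)methyl]deca-1,3-dien-9-yn-8-ol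
Conditions: TIPSCl (1.05 equiv), imidazole, DMF, 0 °C
Reagents that add atoms: chlorotriisopropylsilane CC(C)[Si](Cl)(C(C)C)C(C)C
Why: the bulky silyl chloride should silylate the primary C12 hydroxyl selectively over the secondary propargylic one (steric discrimination in silyl ether formation).

Step 6
Reactants: 9 TIPS ether
Product: 10 (E)-4-methyl-3-[2-(triisopropylsilyloxy)ethyl]-2-[(trimethylsilyl)methyl]deca-1,3-dien-9-yn-8-ol
Conditions: K2CO3 (cat.), MeOH, rt
Reagents that add atoms: none
Why: methanolysis cleaves only the C(sp)–Si bond, leaving the allylsilane and the silyl ether untouched (alkynylsilane protodesilylation).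

Step 7
Reactants: 10 propargylic alcohol
Product: 11 (E)-7-methyl-8-[2-(triisopropylsilyloxy)ethyl]-9-[(trimethylsilyl)methyl]deca-7,9-dien-1-yn-3-one
Conditions: MnO2, CH2Cl2, rt; filter and use at once
Reagents that add atoms: none
Why: activated MnO2 oxidises the propargylic alcohol to the ethynyl ketone under neutral conditions that the acid-sensitive dienylsilane tolerates.

Step 8
Reactants: 11 open-chain dienynone
Product: 12 12-(triisopropylsilyloxy)-17-(trimethylsilyl)-13,14,15,16,18,19-hexanorlabda-5,8-dien-4-one (10β-methyl; C10 R)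
Conditions: N-protonated o-tolyl-oxazaborolidinium triflimide (20 mol%), CH2Cl2 (0.01 M), −78 → −40 °C
Reagents that add atoms: none
Why: Proposed new method: the boron-bound ynone is LUMO-lowered and should undergo a concerted but asynchronous intramolecular [4+2] cycloaddition with the tethered 2-(silylmethyl)diene, the C6–C7 bond leading (C7 is the nucleophilic diene terminus, with developing charge stabilised at C8 by the β-silyl group and at C10 by two alkyl groups) and the C5–C10 bond following, which is the polarity-matched sense for a dienophile activated through the C4 carbonyl. The closest known reaction types are the thermal or Lewis-acid intramolecular Diels–Alder reaction of tethered dienynones, the oxazaborolidinium-catalysed enantioselective Diels–Alder reaction of acyclic enones, and chiral boron Lewis-acid catalysis of Diels–Alder reactions of acetylenic aldehydes; what is new is their combination on an ynone held in the tether. Ring B (C5–C10) closes as the six-membered [4+2] ring through C6–C7 and C5–C10, and ring A (C1–C5, C10) closes in the same event as the six-membered ring spanned by the four-atom tether C1–C4 (fused, type-1 mode). The only stereocentre created is the quaternary C10, set by the catalyst, whose aryl group should block one face of the coordinated ynone so that the diene adds to the other (the catalyst enantiomer is chosen for C10 R, and both are equally available); because the dienophile is an alkyne there is no endo/exo or ring-fusion issue. The step needs the tether outside and the methyl inside at C10, which the E geometry of C9=C10 fixed in steps 1 and 3 secures, and it needs cycloaddition to outrun protodesilylation of the diene, which low temperature and the absence of free protic acid should secure.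

Step 9
Reactants: 12 bicyclic dienone
Product: 14 12-(triisopropylsilyloxy)-17-(trimethylsilyl)-13,14,15,16,18,19-hexanorlabda-4,8-dien-4-yl trifluoromethanesulfonate, via lithium enolate 13 (not isolated)
Conditions: Li, NH3/THF, t-BuOH (1 equiv), −78 °C; evaporate NH3; then PhNTf2, THF, 0 °C → rt
Reagents that add atoms: N-phenylbis(trifluoromethanesulfonimide) O=S(=O)(N(c1ccccc1)S(=O)(=O)C(F)(F)F)C(F)(F)F
Why: dissolving-metal conjugate reduction of the C4(=O)–C5=C6 enone protonates C6 and gives the C4–C5 enolate regiospecifically, and O-triflation traps it as the Δ4 enol triflate (reductive enolate generation and trapping).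

Step 10
Reactants: 14 enol triflate
Product: 15 2-(trimethylsilyl)ethyl 12-(triisopropylsilyloxy)-17-(trimethylsilyl)-13,14,15,16,18-pentanorlabda-4,8-dien-19-oate
Conditions: Pd(OAc)2 (10 mol%), dppf, CO (1 atm), Me3SiCH2CH2OH, Et3N, DMF, 60 °C
Reagents that add atoms: carbon monoxide [C-]#[O+]; 2-(trimethylsilyl)ethanol OCC[Si](C)(C)C
Why: palladium-catalysed alkoxycarbonylation of the vinyl triflate installs C19 on C4 as a fluoride-cleavable ester, so that the hindered axial carboxyl can be freed at the end without attack at its carbonyl.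

Step 11
Reactants: 15 Δ4-enoate
Product: 17 2-(trimethylsilyl)ethyl 12-(triisopropylsilyloxy)-17-(trimethylsilyl)-13,14,15,16-tetranorlabd-8-en-19-oate (5α-H; 4α-CH3; 4β-ester), via lithium ester enolate 16 (not isolated)
Conditions: Li, NH3/THF, t-BuOH (1 equiv), −78 °C; then MeI, −78 → −33 °C
Reagents that add atoms: iodomethane CI
Why: Birch-type reductive alkylation of the α,β-unsaturated ester should protonate C5 axially, anti to the C10 methyl (trans ring fusion), and methyl iodide should then attack the exocyclic ester enolate from the α face, away from the 1,3-diaxial C10 methyl, giving the 4α-methyl/4β-carboxyl centre.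

Step 12
Reactants: 17 allylsilane
Product: 18 2-(trimethylsilyl)ethyl 12-(triisopropylsilyloxy)-13,14,15,16-tetranorlabd-8(17)-en-19-oate
Conditions: CF3CO2H (3 equiv), CH2Cl2, −20 → 0 °C
Reagents that add atoms: none
Why: SE2′ protodesilylation should deliver the proton to C9 axially from the α face, opposite the axial C10 methyl, via the β-silyl cation at C8, setting 9α-H and releasing the exocyclic C8=C17 methylene regiospecifically.

Step 13
Reactants: 18 TIPS ether
Product: 19 2-(trimethylsilyl)ethyl 12-hydroxy-13,14,15,16-tetranorlabd-8(17)-en-19-oate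
Conditions: HF·pyridine, pyridine, THF, 0 °C → rt
Reagents that add atoms: none
Why: buffered HF cleaves the primary silyl ether while the silylethyl ester, which needs unsolvated fluoride, and the exocyclic alkene should survive (silyl ether cleavage).

Step 14
Reactants: 19 primary alcohol
Product: 20 2-(trimethylsilyl)ethyl 12-oxo-13,14,15,16-tetranorlabd-8(17)-en-19-oate
Conditions: Dess–Martin periodinane, NaHCO3, CH2Cl2, 0 °C → rt
Reagents that add atoms: none
Why: buffered Dess–Martin oxidation gives the aldehyde without epimerising C9 or isomerising the exocyclic alkene.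

Step 15
Reactants: 20 aldehyde; 21 methyl propiolate
Product: 22 15-methyl 19-[2-(trimethylsilyl)ethyl] (12S)-12-hydroxy-16-norlabd-8(17)-en-13-yne-15,19-dioate
Conditions: Me2Zn, (R,R)-ProPhenol (20 mol%), Ph3PO (40 mol%), toluene, 4 °C
Reagents that add atoms: none
Why: the catalyst-controlled dinuclear zinc–ProPhenol alkynylation should add the zinc alkynylide of the propiolate to one face of the α-unbranched aldehyde and set C12 as S (the ligand enantiomer is chosen for this sense, its antipode being equally available).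

Step 16
Reactants: 22 γ-hydroxy ynoate
Product: 24 2-(trimethylsilyl)ethyl (12S)-labda-8(17),13-dien-15,12-olid-19-oate, via hydroxy enoate 23 (not isolated)
Conditions: Me2CuLi (3 equiv), THF, −78 °C; aq. NH4Cl, warm to rt
Reagents that add atoms: lithium dimethylcuprate [Li+].C[Cu-]C
Why: syn-carbocupration puts the methyl on C13 cis to the C14 hydrogen, so the (Z)-γ-hydroxy enoate has C12–OH and the ester on the same side and should lactonise to the 4-methylbutenolide (cuprate addition to a γ-hydroxy ynoate).

Step 17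
Reactants: 24 butenolide
Product: 26 (12S,13Z)-12-hydroxylabda-8(17),13-diene-15,19-dioic acid, via lithium carboxylate 25 (not isolated)
Conditions: LiOH, THF/H2O, 0 °C; concentrate; then TBAF, DMF, rt; then 0.5 M HCl to pH 4.5, 0 °C, rapid extraction
Reagents that add atoms: lithium hydroxide [Li+].[OH-]
Why: acyl–oxygen saponification opens the butenolide to the (Z)-γ-hydroxy carboxylate without touching C12, fluoride then fragments the silylethyl ester by attack at silicon, and cold acidification to pH 4.5 should liberate the diacid before it can relactonise.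

**Compound list**

1 | 2-acetyl-γ-butyrolactone | CC(=O)C1CCOC1=O | starting material
2 | (E)-1-(2-oxodihydrofuran-3(2H)-ylidene)ethyl triflate (OTf cis to ring CH2, CH3 cis to C=O) | C/C(OS(=O)(=O)C(F)(F)F)=C1\C(=O)OCC1 | intermediate
3 | 3-(trimethylsilyl)propynal | C[Si](C)(C)C#CC=O | starting material
4 | rac-1-(trimethylsilyl)hex-5-en-1-yn-3-ol | C=CCC(O)C#C[Si](C)(C)C | intermediate
5 | 9-{4-[(9-borabicyclo[3.3.1]nonan-9-yl)oxy]-6-(trimethylsilyl)hex-5-yn-1-yl}-9-borabicyclo[3.3.1]nonane (not isolated) | C[Si](C)(C)C#CC(OB1C2CCCC1CCC2)CCCB1C2CCCC1CCC2 | intermediate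
6 | (E)-3-[6-hydroxy-8-(trimethylsilyl)oct-7-yn-2-ylidene]dihydrofuran-2(3H)-one | C/C(CCCC(O)C#C[Si](C)(C)C)=C1\C(=O)OCC1 | intermediate
7 | (E)-3-(2-hydroxyethyl)-4-methyl-1,10-bis(trimethylsilyl)-2-[(trimethylsilyl)methyl]dec-3-en-9-yne-2,8-diol (not isolated) | C[Si](C)(C)C#CC(O)CCC/C(C)=C(\CCO)C(O)(C[Si](C)(C)C)C[Si](C)(C)C | intermediate
8 | (E)-3-(2-hydroxyethyl)-4-methyl-10-(trimethylsilyl)-2-[(trimethylsilyl)methyl]deca-1,3-dien-9-yn-8-ol | C[Si](C)(C)C#CC(O)CCC/C(C)=C(\CCO)C(=C)C[Si](C)(C)C | intermediate
9 | (E)-4-methyl-3-[2-(triisopropylsilyloxy)ethyl]-10-(trimethylsilyl)-2-[(trimethylsilyl)methyl]deca-1,3-dien-9-yn-8-ol | C[Si](C)(C)C#CC(O)CCC/C(C)=C(\CCO[Si](C(C)C)(C(C)C)C(C)C)C(=C)C[Si](C)(C)C | intermediate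
10 | (E)-4-methyl-3-[2-(triisopropylsilyloxy)ethyl]-2-[(trimethylsilyl)methyl]deca-1,3-dien-9-yn-8-ol | C#CC(O)CCC/C(C)=C(\CCO[Si](C(C)C)(C(C)C)C(C)C)C(=C)C[Si](C)(C)C | intermediate
11 | (E)-7-methyl-8-[2-(triisopropylsilyloxy)ethyl]-9-[(trimethylsilyl)methyl]deca-7,9-dien-1-yn-3-one | C#CC(=O)CCC/C(C)=C(\CCO[Si](C(C)C)(C(C)C)C(C)C)C(=C)C[Si](C)(C)C | intermediate
12 | 12-(triisopropylsilyloxy)-17-(trimethylsilyl)-13,14,15,16,18,19-hexanorlabda-5,8-dien-4-one (10β-CH3, C10 R) | C[C@]12CCCC(=O)C1=CCC(C[Si](C)(C)C)=C2CCO[Si](C(C)C)(C(C)C)C(C)C | intermediate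
13 | lithium enolate of the 4-ketone (O–C4=C5; 10β-CH3) (not isolated) | C[C@]12CCCC([O-])=C1CCC(C[Si](C)(C)C)=C2CCO[Si](C(C)C)(C(C)C)C(C)C.[Li+] | intermediate
14 | 12-(triisopropylsilyloxy)-17-(trimethylsilyl)-13,14,15,16,18,19-hexanorlabda-4,8-dien-4-yl triflate (10β-CH3) | C[C@]12CCCC(OS(=O)(=O)C(F)(F)F)=C1CCC(C[Si](C)(C)C)=C2CCO[Si](C(C)C)(C(C)C)C(C)C | intermediate
15 | 2-(trimethylsilyl)ethyl 12-(triisopropylsilyloxy)-17-(trimethylsilyl)-13,14,15,16,18-pentanorlabda-4,8-dien-19-oate (10β-CH3) | C[C@]12CCCC(C(=O)OCC[Si](C)(C)C)=C1CCC(C[Si](C)(C)C)=C2CCO[Si](C(C)C)(C(C)C)C(C)C | intermediate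
16 | lithium enolate of the 19-ester (C4=C19; 5α-H, 10β-CH3) (not isolated) | C[Si](C)(C)CC=1CC[C@@H]2[C@](C)(CCCC2=C([O-])OCC[Si](C)(C)C)C=1CCO[Si](C(C)C)(C(C)C)C(C)C.[Li+] | intermediate
17 | 2-(trimethylsilyl)ethyl 12-(triisopropylsilyloxy)-17-(trimethylsilyl)-13,14,15,16-tetranorlabd-8-en-19-oate (5α-H, 4α-CH3, 4β-ester, 10β-CH3) | C[Si](C)(C)CC=1CC[C@@H]2[C@](C)(CCC[C@]2(C)C(=O)OCC[Si](C)(C)C)C=1CCO[Si](C(C)C)(C(C)C)C(C)C | intermediate
18 | 2-(trimethylsilyl)ethyl 12-(triisopropylsilyloxy)-13,14,15,16-tetranorlabd-8(17)-en-19-oate (9α-H) | C=C1CC[C@@H]2[C@](C)(CCC[C@]2(C)C(=O)OCC[Si](C)(C)C)[C@H]1CCO[Si](C(C)C)(C(C)C)C(C)C | intermediate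
19 | 2-(trimethylsilyl)ethyl 12-hydroxy-13,14,15,16-tetranorlabd-8(17)-en-19-oate | C=C1CC[C@@H]2[C@](C)(CCC[C@]2(C)C(=O)OCC[Si](C)(C)C)[C@H]1CCO | intermediate
20 | 2-(trimethylsilyl)ethyl 12-oxo-13,14,15,16-tetranorlabd-8(17)-en-19-oate | C=C1CC[C@@H]2[C@](C)(CCC[C@]2(C)C(=O)OCC[Si](C)(C)C)[C@H]1CC=O | intermediate
21 | methyl propiolate | C#CC(=O)OC | starting material
22 | 15-methyl 19-[2-(trimethylsilyl)ethyl] (12S)-12-hydroxy-16-norlabd-8(17)-en-13-yne-15,19-dioate | C=C1CC[C@@H]2[C@](C)(CCC[C@]2(C)C(=O)OCC[Si](C)(C)C)[C@H]1C[C@H](O)C#CC(=O)OC | intermediate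
23 | 15-methyl 19-[2-(trimethylsilyl)ethyl] (12S,13Z)-12-hydroxylabda-8(17),13-diene-15,19-dioate (not isolated) | C=C1CC[C@@H]2[C@](C)(CCC[C@]2(C)C(=O)OCC[Si](C)(C)C)[C@H]1C[C@H](O)/C(C)=C\C(=O)OC | intermediate
24 | 2-(trimethylsilyl)ethyl (12S)-labda-8(17),13-dien-15,12-olid-19-oate | C=C1CC[C@@H]2[C@](C)(CCC[C@]2(C)C(=O)OCC[Si](C)(C)C)[C@H]1C[C@@H]1OC(=O)C=C1C | intermediate
25 | lithium (12S,13Z)-12-hydroxy-19-[2-(trimethylsilyl)ethoxy]-19-oxolabda-8(17),13-dien-15-oate (not isolated) | C=C1CC[C@@H]2[C@](C)(CCC[C@]2(C)C(=O)OCC[Si](C)(C)C)[C@H]1C[C@H](O)/C(C)=C\C(=O)[O-].[Li+] | intermediate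
26 | (12S,13Z)-12-hydroxylabda-8(17),13-diene-15,19-dioic acid (4S,5R,9S,10R) | C=C1CC[C@@H]2[C@](C)(CCC[C@]2(C)C(=O)O)[C@H]1C[C@H](O)/C(C)=C\C(=O)O | target

**Step count and risks**

Total step count: 17. Longest linear sequence: 16 (steps 1 and 3–17; step 2 is a one-step branch).

Steps most likely to fail:

1. Step 8 (Proposed new method). The catalyst may discriminate the two faces of the coordinated ynone poorly, since an ynone offers no α-vinyl C–H for two-point binding, and the acid-sensitive diene may be protodesilylated or oligomerised before it cyclises. The fallback sets out from 10 and returns at 14, using only known chemistry. Semi-hydrogenation of the terminal alkyne of 10 (H2, Lindlar catalyst, quinoline) would give the vinyl carbinol F1, and MnO2 oxidation the trienone F2. F2 is an acyclic enone, an established dienophile class for the same oxazaborolidinium catalyst (enantiomer as required for F3), and its endo-selective intramolecular Diels–Alder reaction should give the cis-fused octalone F3 with C10 set. Thermodynamic enolisation toward the ring fusion (KHMDS, 0.95 equiv, THF, equilibration at rt, then PhNTf2) would erase C5 and deliver triflate 14.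

2. Step 11. The ester enolate may be protonated before it is alkylated, the ester may be over-reduced, or the C-methylation may show incomplete facial control. The fallback sets out from 15 and returns at 17 by separating reduction from alkylation. Li/NH3 with one equivalent of t-BuOH followed by a solid NH4Cl quench would give the saturated ester F4 (5α-H, C4 epimers); regeneration of the enolate with LDA in THF/HMPA at −78 °C and methylation with MeI, again from the α face, would give 17.

3. Step 17. The butenolide may epimerise at C12 through its furanolate before hydroxide opens the ring, and the hydroxy acid may relactonise during acidification. The fallback sets out from 22 and returns at 26 without ever forming the butenolide. Silylation (TESCl, imidazole) would give the triethylsilyl ether F5, and Me2CuLi the (Z)-enoate F6, which cannot lactonise. LiOH hydrolysis of the methyl ester would give the mono-acid F7, and TBAF would then remove the silyl ether and the silylethyl ester together, so that the dicarboxylate is only neutralised (pH 4.5 buffer, 0 °C) at the very end to give 26.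

**Further compounds**

F1 | step 8 | (E)-4-methyl-3-[2-(triisopropylsilyloxy)ethyl]-2-[(trimethylsilyl)methyl]deca-1,3,9-trien-8-ol | C=CC(O)CCC/C(C)=C(\CCO[Si](C(C)C)(C(C)C)C(C)C)C(=C)C[Si](C)(C)C
F2 | step 8 | (E)-7-methyl-8-[2-(triisopropylsilyloxy)ethyl]-9-[(trimethylsilyl)methyl]deca-1,7,9-trien-3-one | C=CC(=O)CCC/C(C)=C(\CCO[Si](C(C)C)(C(C)C)C(C)C)C(=C)C[Si](C)(C)C
F3 | step 8 | cis-fused 12-(triisopropylsilyloxy)-17-(trimethylsilyl)-13,14,15,16,18,19-hexanorlabd-8-en-4-one (5β-H, 10β-CH3) | C[C@]12CCCC(=O)[C@H]1CCC(C[Si](C)(C)C)=C2CCO[Si](C(C)C)(C(C)C)C(C)C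
F4 | step 11 | 2-(trimethylsilyl)ethyl 12-(triisopropylsilyloxy)-17-(trimethylsilyl)-13,14,15,16,18-pentanorlabd-8-en-19-oate (5α-H, C4 epimers) | C[Si](C)(C)CC=1CC[C@@H]2[C@](C)(CCCC2C(=O)OCC[Si](C)(C)C)C=1CCO[Si](C(C)C)(C(C)C)C(C)C
F5 | step 17 | 15-methyl 19-[2-(trimethylsilyl)ethyl] (12S)-12-(triethylsilyloxy)-16-norlabd-8(17)-en-13-yne-15,19-dioate | C=C1CC[C@@H]2[C@](C)(CCC[C@]2(C)C(=O)OCC[Si](C)(C)C)[C@H]1C[C@H](O[Si](CC)(CC)CC)C#CC(=O)OC
F6 | step 17 | 15-methyl 19-[2-(trimethylsilyl)ethyl] (12S,13Z)-12-(triethylsilyloxy)labda-8(17),13-diene-15,19-dioate | C=C1CC[C@@H]2[C@](C)(CCC[C@]2(C)C(=O)OCC[Si](C)(C)C)[C@H]1C[C@H](O[Si](CC)(CC)CC)/C(C)=C\C(=O)OC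
F7 | step 17 | (12S,13Z)-12-(triethylsilyloxy)-19-[2-(trimethylsilyl)ethoxy]-19-oxolabda-8(17),13-dien-15-oic acid | C=C1CC[C@@H]2[C@](C)(CCC[C@]2(C)C(=O)OCC[Si](C)(C)C)[C@H]1C[C@H](O[Si](CC)(CC)CC)/C(C)=C\C(=O)O
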